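**Retrosynthetic overview**

1. Germacrane numbering is used: C1 ketone, C2 furanone CH, C3 furanone O-bearing sp2 carbon, Z C4=C5 (methyl on C4), C6 lactone CH–O, C7 fusion CH, C8 ester carbinol, C9 CH2, C10 quaternary C–O (its oxygen is O10), C11–C13 α-methylene lactone. The side-chain acetate is set last, from a silyl ether.
2. Key disconnection: the 3(2H)-furanone is cut at C1–C2 and O10–C3. This also opens the ten-membered carbocycle and gives seco compound 23 with a C1 thioester, a free C10 hydroxyl and a terminal C2≡C3 alkyne.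
3. Enabling feature: O10–C10–C1(=O) is an α-hydroxy acyl unit, and the Z C4=C5 alkene on the trans-fused γ-lactone turns the C2≡C3 alkyne back toward C1. Acylation of C2 by C1 therefore makes C3 the β-carbon of an ynone in 5-endo reach of O10.
4. 23 comes from Mitsunobu inversion/esterification at C8 and a C7–C8 Barbier allylation of aldehyde 15 (C8–C10 and C1, from (R)-lactic acid) with bromobutenolide 8 (C2–C7 and C11–C13, from (2Z)-3-methylpent-2-en-4-yn-1-ol).
5. Ring order: γ-lactone first (ring-closing metathesis, step 5), then the ten-membered carbocycle and the furanone together (step 15).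

Key step: step 15

Remark: the zinc allylation of step 12 is assumed to pass through the closed chair transition state of a ring-locked E-type allylmetal, so C8 is expected first as its S epimer and is inverted in step 13.

**Route**

Step 1
Reactants: 1 (2Z)-3-methylpent-2-en-4-yn-1-ol
Product: 3 (2Z)-3-methyl-5-(trimethylsilyl)pent-2-en-4-yn-1-ol, via bis-silyl ether 2 (not isolated)
Conditions: EtMgBr (2.2 equiv), THF, 0 to 40 °C; Me3SiCl (2.3 equiv), 0 °C to rt; then 1 M HCl, rt
Reagents that add atoms: chlorotrimethylsilane, C[Si](C)(C)Cl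
Why: The alkoxide–acetylide dianion is silylated on oxygen and on carbon (acetylide C-silylation) and the acid work-up should cleave only the labile O–Si bond, so the alkyne is masked for the zinc and ruthenium steps and the Z alkene is not touched.

Step 2
Reactants: 3 (2Z)-3-methyl-5-(trimethylsilyl)pent-2-en-4-yn-1-ol
Product: 4 (2Z)-3-methyl-5-(trimethylsilyl)pent-2-en-4-ynal
Conditions: MnO2 (activated, excess), CH2Cl2, rt, dark; filtered and used crude
Reagents that add atoms: none
Why: MnO2 oxidizes allylic alcohols selectively under neutral conditions (allylic alcohol oxidation), and a short reaction in the dark with direct use of the aldehyde should limit Z to E drift of the enal.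

Step 3
Reactants: 4 (2Z)-3-methyl-5-(trimethylsilyl)pent-2-en-4-ynal
Product: 5 (3S,4Z)-5-methyl-7-(trimethylsilyl)hepta-1,4-dien-6-yn-3-ol
Conditions: Zn(CH=CH2)2 (salt-free solution, 1.5 equiv), (−)-MIB [(2S)-3-exo-morpholinoisoborneol, 10 mol%], toluene, −30 to 0 °C; aq NH4Cl
Reagents that add atoms: divinylzinc, C=C[Zn]C=C
Why: In this amino-alcohol-catalysed asymmetric addition of an alkenylzinc to an aldehyde, the ligand enantiomer is chosen to deliver vinyl to the Si face, which should set the carbinol (future C6) as S, and the silyl-capped alkyne is inert to the zinc reagent.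

Step 4
Reactants: 5 (3S,4Z)-5-methyl-7-(trimethylsilyl)hepta-1,4-dien-6-yn-3-ol; 6 2-(bromomethyl)prop-2-enoic acid
Product: 7 (3S,4Z)-5-methyl-7-(trimethylsilyl)hepta-1,4-dien-6-yn-3-yl 2-(bromomethyl)prop-2-enoate
Conditions: DCC, DMAP (5 mol%), CH2Cl2, −10 to 0 °C
Reagents that add atoms: none
Why: Steglich esterification acylates the secondary alcohol on oxygen without touching the stereocentre, and the low temperature with only catalytic DMAP should spare the allylic bromide.

Step 5
Reactants: 7 (3S,4Z)-5-methyl-7-(trimethylsilyl)hepta-1,4-dien-6-yn-3-yl 2-(bromomethyl)prop-2-enoate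
Product: 8 (5R)-3-(bromomethyl)-5-[(1Z)-2-methyl-4-(trimethylsilyl)but-1-en-3-yn-1-yl]furan-2(5H)-one
Conditions: second-generation Hoveyda–Grubbs catalyst (5 mol%), toluene (0.01 M), 80 °C, argon sparge
Reagents that add atoms: none
Why: Ring-closing metathesis should start at the monosubstituted vinyl group and close onto the acrylate to form the butenolide with loss of ethene, while the trisubstituted enyne alkene and the silyl-capped alkyne are poor metathesis partners; the stereocentre is not involved and is named R only because the priorities change.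

Step 6
Reactants: 9 (2R)-2-hydroxypropanoic acid ((R)-lactic acid)
Product: 10 (2R,5R)-2-tert-butyl-5-methyl-1,3-dioxolan-4-one
Conditions: t-BuCHO, TsOH (cat.), pentane, reflux, Dean–Stark; cis isomer purified by low-temperature recrystallization
Reagents that add atoms: pivalaldehyde, CC(C)(C)C=O
Why: Acid-catalysed acetalization of the α-hydroxy acid should favour the cis dioxolanone, which stores the lactic acid configuration in the new acetal carbon (first stage of self-regeneration of stereocentres).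

Step 7
Reactants: 10 (2R,5R)-2-tert-butyl-5-methyl-1,3-dioxolan-4-one
Product: 12 (2R,5S)-2-tert-butyl-5-methyl-5-(prop-2-en-1-yl)-1,3-dioxolan-4-one, via lithium enolate 11 (not isolated)
Conditions: LiN(iPr)2, THF, −78 °C; allyl bromide, −78 to −30 °C
Reagents that add atoms: allyl bromide, C=CCBr
Why: The lithium enolate should be alkylated on the face opposite the tert-butyl group (diastereoselective enolate alkylation with self-regeneration of the stereocentre), which sets the quaternary carbon (future C10) in the configuration that is S in the open-chain thioester.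

Step 8
Reactants: 12 (2R,5S)-2-tert-butyl-5-methyl-5-(prop-2-en-1-yl)-1,3-dioxolan-4-one
Product: 13 S-ethyl (2S)-2-hydroxy-2-methylpent-4-enethioate
Conditions: AlMe3, EtSH, CH2Cl2, 0 °C to rt; aq HCl
Reagents that add atoms: ethanethiol, CCS
Why: The aluminium thiolate formed from AlMe3 and the thiol converts the activated dioxolanone carbonyl into the thioester (aluminium-thiolate ester-to-thioester exchange), and the hemiacetal alkoxide left behind collapses on work-up to the free tertiary alcohol without touching the quaternary centre.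

Step 9
Reactants: 13 S-ethyl (2S)-2-hydroxy-2-methylpent-4-enethioate
Product: 15 S-ethyl (2S)-2-hydroxy-2-methyl-4-oxobutanethioate, via ozonide 14 (not isolated)
Conditions: O3, CH2Cl2, −78 °C (indicator dye); PPh3, −78 °C to rt
Reagents that add atoms: ozone, [O-][O+]=O
Why: Ozonolysis with reductive work-up cleaves the terminal alkene to the C8 aldehyde, while the thioester and the tertiary alcohol should be inert at low temperature when over-ozonation is avoided.

Step 10
Reactants: 16 {[tert-butyl(dimethyl)silyl]oxy}acetaldehyde; 17 ethyl 2-(triphenylphosphoranylidene)propanoate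
Product: 18 ethyl (2E)-4-{[tert-butyl(dimethyl)silyl]oxy}-2-methylbut-2-enoate
Conditions: CH2Cl2, rt
Reagents that add atoms: none
Why: The Wittig reaction of a stabilized ylide should give the E trisubstituted enoate.

Step 11
Reactants: 18 ethyl (2E)-4-{[tert-butyl(dimethyl)silyl]oxy}-2-methylbut-2-enoate
Product: 19 (2E)-4-{[tert-butyl(dimethyl)silyl]oxy}-2-methylbut-2-enoic acid
Conditions: LiOH, THF/H2O, 0 °C to rt; then HCl to pH 4 at 0 °C
Reagents that add atoms: lithium hydroxide, [Li+].[OH-]
Why: Saponification cleaves the ethyl ester, and the primary silyl ether should survive mild base and careful acidification.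

Step 12
Reactants: 8 (5R)-3-(bromomethyl)-5-[(1Z)-2-methyl-4-(trimethylsilyl)but-1-en-3-yn-1-yl]furan-2(5H)-one; 15 S-ethyl (2S)-2-hydroxy-2-methyl-4-oxobutanethioate
Product: 21 S-ethyl (2S,4S)-2,4-dihydroxy-2-methyl-4-{(2R,3R)-4-methylidene-2-[(1Z)-2-methyl-4-(trimethylsilyl)but-1-en-3-yn-1-yl]-5-oxooxolan-3-yl}butanethioate, via allylzinc bromide 20 (not isolated)
Conditions: Zn dust, THF/sat. aq NH4Cl, 0 °C to rt; product used at once
Reagents that add atoms: none
Why: Zinc inserts into the allylic bromide and the 2-(alkoxycarbonyl)allylzinc adds through its γ-carbon (Barbier allylation, SE2′ through a closed Zimmerman–Traxler chair); attack on C7 anti to the C6 substituent should give the trans lactone (C7 R), and the ring-locked E-type allyl unit should give the anti carbinol (C8 S), the epimer that the next step inverts.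

Step 13
Reactants: 21 the (2S,4S)-dihydroxy thioester lactone of step 12; 19 (2E)-4-{[tert-butyl(dimethyl)silyl]oxy}-2-methylbut-2-enoic acid
Product: 22 S-ethyl (2S,4R)-4-{[(2E)-4-{[tert-butyl(dimethyl)silyl]oxy}-2-methylbut-2-enoyl]oxy}-2-hydroxy-2-methyl-4-{(2R,3R)-4-methylidene-2-[(1Z)-2-methyl-4-(trimethylsilyl)but-1-en-3-yn-1-yl]-5-oxooxolan-3-yl}butanethioate
Conditions: PPh3, DIAD, toluene, 0 °C to rt
Reagents that add atoms: none
Why: The Mitsunobu esterification activates only the secondary C8 hydroxyl (the tertiary C10 hydroxyl does not react) and the carboxylate displaces it by SN2 with inversion, which sets C8 as R and brings in the side-chain skeleton in one operation.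

Step 14
Reactants: 22 the (2S,4R) ester thioester with the silyl-capped alkyne of step 13
Product: 23 S-ethyl (2S,4R)-4-{[(2E)-4-{[tert-butyl(dimethyl)silyl]oxy}-2-methylbut-2-enoyl]oxy}-2-hydroxy-2-methyl-4-{(2R,3R)-4-methylidene-2-[(1Z)-2-methylbut-1-en-3-yn-1-yl]-5-oxooxolan-3-yl}butanethioate
Conditions: Bu4NF (1.05 equiv), AcOH (1.2 equiv), THF, −20 °C, short reaction time
Reagents that add atoms: none
Why: Fluoride cleaves the C(sp)–Si bond much faster than the primary O–Si bond at low temperature (protodesilylation of an alkynylsilane), and the acetic acid buffer should protect the thioester and the α-methylene lactone.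

Step 15
Reactants: 23 the seco thioester with the terminal alkyne of step 14
Product: 25 (3aR,4R,6S,10Z,11aR)-6,10-dimethyl-3-methylidene-2,7-dioxo-2,3,3a,4,5,6,7,11a-octahydro-6,9-epoxycyclodeca[b]furan-4-yl (2E)-4-{[tert-butyl(dimethyl)silyl]oxy}-2-methylbut-2-enoate, via macrocyclic hydroxy ynone 24 (not isolated)
Conditions: PdCl2(dppf) (10 mol%), P(2-furyl)3 (25 mol%), CuI (copper iodide, 1.7 equiv), Et3N, DMF, 50 °C, slow addition of 23 (final 1 mM), argon
Reagents that add atoms: none
Why: Proposed new method: zerovalent palladium should insert into the C1–S bond of the thioester, the copper acetylide made from the terminal C2≡C3 alkyne with CuI and Et3N should transmetalate, and reductive elimination should join C1 to C2 to give the ten-membered α′-hydroxy ynone 24, in which the tertiary C10 hydroxyl adds to C3 and protonation at C2 gives the 3(2H)-furanone. The closest known reaction types are the palladium/copper coupling of thioesters with terminal alkynes to ynones (an acyl Sonogashira-type ketone synthesis) and the base- or metal-promoted cycloisomerization of α′-hydroxy ynones to 3(2H)-furanones, which are here merged and run as a macrocyclization. The ten-membered carbocycle closes by C(sp2)–C(sp) reductive elimination from an eleven-membered acyl(alkynyl)palladium ring, and the furanone closes by a transannular 5-endo-dig oxa-Michael addition that releases the bending strain of the cyclic ynone. No stereocentre is formed, and C6, C7, C8 and C10 should not epimerize because C10 is quaternary and no enolizable or ionizable centre is activated. The step needs ring closure in preference to intermolecular coupling, which high dilution with slow addition, the Z C4=C5 alkene and the trans-fused lactone (both turn the chain back on itself) should secure, and it needs O–C3 bond formation only, which is secured because the C10 oxygen is the one nucleophile within five-membered reach of the ynone β-carbon while the C8 oxygen is acylated. The side chain carries an allylic silyl ether and not the acetate, so it offers no ionizable allylic leaving group to zerovalent palladium.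

Step 16
Reactants: 25 the silyl-protected furanone macrocycle of step 15
Product: 26 (3aR,4R,6S,10Z,11aR)-6,10-dimethyl-3-methylidene-2,7-dioxo-2,3,3a,4,5,6,7,11a-octahydro-6,9-epoxycyclodeca[b]furan-4-yl (2E)-4-hydroxy-2-methylbut-2-enoate
Conditions: HF·pyridine, pyridine, THF, 0 °C to rt
Reagents that add atoms: none
Why: Buffered HF·pyridine removes the primary silyl ether (fluoride desilylation) under mildly acidic conditions that the furanone, the α-methylene lactone and the ester should tolerate.

Step 17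
Reactants: 26 the primary allylic alcohol of step 16
Product: 27 (3aR,4R,6S,10Z,11aR)-6,10-dimethyl-3-methylidene-2,7-dioxo-2,3,3a,4,5,6,7,11a-octahydro-6,9-epoxycyclodeca[b]furan-4-yl (2E)-4-(acetyloxy)-2-methylbut-2-enoate
Conditions: Ac2O, pyridine, CH2Cl2, 0 °C
Reagents that add atoms: acetic anhydride, CC(=O)OC(C)=O
Why: O-Acetylation of the primary allylic alcohol is fast at 0 °C and needs no strong base or nucleophile that could add to the α-methylene lactone, so it should give the target.

**Compound list**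

1 | (2Z)-3-methylpent-2-en-4-yn-1-ol | OC/C=C(/C)C#C | starting material
2 | trimethyl{[(2Z)-3-methyl-5-(trimethylsilyl)pent-2-en-4-yn-1-yl]oxy}silane | C[Si](C)(C)OC/C=C(/C)C#C[Si](C)(C)C | intermediate
3 | (2Z)-3-methyl-5-(trimethylsilyl)pent-2-en-4-yn-1-ol | OC/C=C(/C)C#C[Si](C)(C)C | intermediate
4 | (2Z)-3-methyl-5-(trimethylsilyl)pent-2-en-4-ynal | O=C/C=C(/C)C#C[Si](C)(C)C | intermediate
5 | (3S,4Z)-5-methyl-7-(trimethylsilyl)hepta-1,4-dien-6-yn-3-ol | O[C@H](/C=C(/C)C#C[Si](C)(C)C)C=C | intermediate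
6 | 2-(bromomethyl)prop-2-enoic acid | OC(=O)C(=C)CBr | starting material
7 | (3S,4Z)-5-methyl-7-(trimethylsilyl)hepta-1,4-dien-6-yn-3-yl 2-(bromomethyl)prop-2-enoate | C=C(CBr)C(=O)O[C@H](/C=C(/C)C#C[Si](C)(C)C)C=C | intermediate
8 | (5R)-3-(bromomethyl)-5-[(1Z)-2-methyl-4-(trimethylsilyl)but-1-en-3-yn-1-yl]furan-2(5H)-one | O=C1O[C@H](/C=C(/C)C#C[Si](C)(C)C)C=C1CBr | intermediate
9 | (2R)-2-hydroxypropanoic acid ((R)-lactic acid) | C[C@@H](O)C(=O)O | starting material
10 | (2R,5R)-2-tert-butyl-5-methyl-1,3-dioxolan-4-one | C[C@H]1O[C@@H](C(C)(C)C)OC1=O | intermediate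
11 | lithium (2R)-2-tert-butyl-5-methyl-1,3-dioxol-4-olate | [Li+].[O-]C1=C(C)O[C@@H](C(C)(C)C)O1 | intermediate
12 | (2R,5S)-2-tert-butyl-5-methyl-5-(prop-2-en-1-yl)-1,3-dioxolan-4-one | C[C@@]1(CC=C)O[C@@H](C(C)(C)C)OC1=O | intermediate
13 | S-ethyl (2S)-2-hydroxy-2-methylpent-4-enethioate | C=CC[C@](C)(O)C(=O)SCC | intermediate
14 | S-ethyl (2S)-2-hydroxy-2-methyl-3-(1,2,4-trioxolan-3-yl)propanethioate (ozonide, either configuration at the trioxolane carbon) | C1OC(C[C@](C)(O)C(=O)SCC)OO1 | intermediate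
15 | S-ethyl (2S)-2-hydroxy-2-methyl-4-oxobutanethioate | O=CC[C@](C)(O)C(=O)SCC | intermediate
16 | {[tert-butyl(dimethyl)silyl]oxy}acetaldehyde | CC(C)(C)[Si](C)(C)OCC=O | starting material
17 | ethyl 2-(triphenylphosphoranylidene)propanoate | CCOC(=O)C(C)=P(c1ccccc1)(c1ccccc1)c1ccccc1 | starting material
18 | ethyl (2E)-4-{[tert-butyl(dimethyl)silyl]oxy}-2-methylbut-2-enoate | CCOC(=O)/C(C)=C/CO[Si](C)(C)C(C)(C)C | intermediate
19 | (2E)-4-{[tert-butyl(dimethyl)silyl]oxy}-2-methylbut-2-enoic acid | OC(=O)/C(C)=C/CO[Si](C)(C)C(C)(C)C | intermediate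
20 | bromo({(5R)-5-[(1Z)-2-methyl-4-(trimethylsilyl)but-1-en-3-yn-1-yl]-2-oxo-2,5-dihydrofuran-3-yl}methyl)zinc | O=C1O[C@H](/C=C(/C)C#C[Si](C)(C)C)C=C1C[Zn]Br | intermediate
21 | S-ethyl (2S,4S)-2,4-dihydroxy-2-methyl-4-{(2R,3R)-4-methylidene-2-[(1Z)-2-methyl-4-(trimethylsilyl)but-1-en-3-yn-1-yl]-5-oxooxolan-3-yl}butanethioate | C=C1C(=O)O[C@H](/C=C(/C)C#C[Si](C)(C)C)[C@H]1[C@@H](O)C[C@](C)(O)C(=O)SCC | intermediate
22 | S-ethyl (2S,4R)-4-{[(2E)-4-{[tert-butyl(dimethyl)silyl]oxy}-2-methylbut-2-enoyl]oxy}-2-hydroxy-2-methyl-4-{(2R,3R)-4-methylidene-2-[(1Z)-2-methyl-4-(trimethylsilyl)but-1-en-3-yn-1-yl]-5-oxooxolan-3-yl}butanethioate | C=C1C(=O)O[C@H](/C=C(/C)C#C[Si](C)(C)C)[C@H]1[C@H](OC(=O)/C(C)=C/CO[Si](C)(C)C(C)(C)C)C[C@](C)(O)C(=O)SCC | intermediate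
23 | S-ethyl (2S,4R)-4-{[(2E)-4-{[tert-butyl(dimethyl)silyl]oxy}-2-methylbut-2-enoyl]oxy}-2-hydroxy-2-methyl-4-{(2R,3R)-4-methylidene-2-[(1Z)-2-methylbut-1-en-3-yn-1-yl]-5-oxooxolan-3-yl}butanethioate | C=C1C(=O)O[C@H](/C=C(/C)C#C)[C@H]1[C@H](OC(=O)/C(C)=C/CO[Si](C)(C)C(C)(C)C)C[C@](C)(O)C(=O)SCC | intermediate
24 | (3aR,4R,6S,10Z,11aR)-6-hydroxy-6,10-dimethyl-3-methylidene-2,7-dioxo-2,3,3a,4,5,6,7,11a-octahydro-8,9-didehydrocyclodeca[b]furan-4-yl (2E)-4-{[tert-butyl(dimethyl)silyl]oxy}-2-methylbut-2-enoate (ten-membered α′-hydroxy ynone) | C=C1C(=O)O[C@@H]2/C=C(/C)C#CC(=O)[C@@](C)(O)C[C@@H](OC(=O)/C(C)=C/CO[Si](C)(C)C(C)(C)C)[C@@H]12 | intermediate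
25 | (3aR,4R,6S,10Z,11aR)-6,10-dimethyl-3-methylidene-2,7-dioxo-2,3,3a,4,5,6,7,11a-octahydro-6,9-epoxycyclodeca[b]furan-4-yl (2E)-4-{[tert-butyl(dimethyl)silyl]oxy}-2-methylbut-2-enoate | C=C1C(=O)O[C@@H]2/C=C(/C)C3=CC(=O)[C@](C)(C[C@@H](OC(=O)/C(C)=C/CO[Si](C)(C)C(C)(C)C)[C@@H]12)O3 | intermediate
26 | (3aR,4R,6S,10Z,11aR)-6,10-dimethyl-3-methylidene-2,7-dioxo-2,3,3a,4,5,6,7,11a-octahydro-6,9-epoxycyclodeca[b]furan-4-yl (2E)-4-hydroxy-2-methylbut-2-enoate | C=C1C(=O)O[C@@H]2/C=C(/C)C3=CC(=O)[C@](C)(C[C@@H](OC(=O)/C(C)=C/CO)[C@@H]12)O3 | intermediate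
27 | (3aR,4R,6S,10Z,11aR)-6,10-dimethyl-3-methylidene-2,7-dioxo-2,3,3a,4,5,6,7,11a-octahydro-6,9-epoxycyclodeca[b]furan-4-yl (2E)-4-(acetyloxy)-2-methylbut-2-enoate | C=C1C(=O)O[C@@H]2/C=C(/C)C3=CC(=O)[C@](C)(C[C@@H](OC(=O)/C(C)=C/COC(C)=O)[C@@H]12)O3 | target

**Step count and risks**

Total step count: 17. Longest linear sequence: 11 steps (steps 1–5 and 12–17, from 1).

Steps most likely to fail:

Step 15 (Proposed new method). The acylpalladium may lose CO, the coupling may run between two molecules and give oligomers, or the strained ynone may decompose before the hydroxyl adds. The fallback uses known reactions, sets out from 22 and comes back at 25. The thioester of 22 is reduced by Fukuyama reduction (Et3SiH, Pd/C, acetone) to the aldehyde (1R,3S)-3-hydroxy-3-methyl-1-{(2R,3R)-4-methylidene-2-[(1Z)-2-methyl-4-(trimethylsilyl)but-1-en-3-yn-1-yl]-5-oxooxolan-3-yl}-4-oxobutyl (2E)-4-{[tert-butyl(dimethyl)silyl]oxy}-2-methylbut-2-enoate F1. The alkynylsilane is converted with N-iodosuccinimide and catalytic AgNO3 into the iodoalkyne (1R,3S)-3-hydroxy-1-{(2R,3R)-2-[(1Z)-4-iodo-2-methylbut-1-en-3-yn-1-yl]-4-methylidene-5-oxooxolan-3-yl}-3-methyl-4-oxobutyl (2E)-4-{[tert-butyl(dimethyl)silyl]oxy}-2-methylbut-2-enoate F2. An intramolecular Nozaki–Hiyama–Kishi alkynylation (CrCl2, catalytic NiCl2, THF, high dilution) closes the ten-membered ring to the propargylic diol (3aR,4R,6S,10Z,11aR)-6,7-dihydroxy-6,10-dimethyl-3-methylidene-2-oxo-2,3,3a,4,5,6,7,11a-octahydro-8,9-didehydrocyclodeca[b]furan-4-yl (2E)-4-{[tert-butyl(dimethyl)silyl]oxy}-2-methylbut-2-enoate F3 (either configuration at the new carbinol). Oxidation of the secondary propargylic alcohol (MnO2 or IBX) gives ynone 24, and catalytic AuCl3 (or Et2NH) closes the furanone to 25. C1–C2 and O10–C3 are then made in separate steps, and the carbon–carbon bond is made by carbonyl addition instead of reductive elimination.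

Step 13. The activated C8 oxyphosphonium may eliminate toward C7 or C9, the thioester carbonyl oxygen may attack C8 and form a γ-lactone, or the weakly acidic enoic acid may esterify too slowly. The fallback sets out from 8 and 15 and comes back at 22. Bromide 8 is converted with (Bu3Sn)2 and catalytic Pd(PPh3)4 into the allylstannane (5R)-5-[(1Z)-2-methyl-4-(trimethylsilyl)but-1-en-3-yn-1-yl]-3-[(tributylstannyl)methyl]furan-2(5H)-one F4. BF3·OEt2 at −78 °C promotes addition of F4 to aldehyde 15 through an open antiperiplanar transition state, which for γ-substituted allylstannanes should lead to the syn carbinol with attack again anti to the C6 substituent, S-ethyl (2S,4R)-2,4-dihydroxy-2-methyl-4-{(2R,3R)-4-methylidene-2-[(1Z)-2-methyl-4-(trimethylsilyl)but-1-en-3-yn-1-yl]-5-oxooxolan-3-yl}butanethioate F5. Steglich esterification of the secondary hydroxyl of F5 with acid 19 (DCC, DMAP), with retention, gives 22. C8 is then set in the carbon–carbon bond formation and no inversion is needed.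

Step 5. The ruthenium carbene may be consumed by the allylic bromide or by enyne metathesis on the silyl alkyne, or the ring may close from the wrong alkene with loss of the enyne arm. The fallback sets out from 4 and comes back at 8 (it also bypasses steps 3 and 4). A zinc/ProPhenol-catalysed asymmetric alkynylation of 4 with tert-butyl(dimethyl)(prop-2-yn-1-yloxy)silane (Me2Zn, ligand enantiomer chosen for the 5R alcohol) gives (3Z,5R)-8-{[tert-butyl(dimethyl)silyl]oxy}-3-methyl-1-(trimethylsilyl)oct-3-ene-1,6-diyn-5-ol F6. Hydroxyl-directed trans-hydroalumination with NaAlH2(OCH2CH2OMe)2 followed by iodine gives the iodoalkene (2Z,4R,5Z)-1-{[tert-butyl(dimethyl)silyl]oxy}-2-iodo-6-methyl-8-(trimethylsilyl)octa-2,5-dien-7-yn-4-ol F7. Carbonylative lactonization (CO, PdCl2(PPh3)2, Et3N) gives the butenolide (5R)-3-({[tert-butyl(dimethyl)silyl]oxy}methyl)-5-[(1Z)-2-methyl-4-(trimethylsilyl)but-1-en-3-yn-1-yl]furan-2(5H)-one F8. HF·pyridine frees the alcohol (5R)-3-(hydroxymethyl)-5-[(1Z)-2-methyl-4-(trimethylsilyl)but-1-en-3-yn-1-yl]furan-2(5H)-one F9, and CBr4/PPh3 (Appel bromination) gives 8. The lactone ring is then built by carbonylation instead of metathesis.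

Further compounds

F1 | step 15 | (1R,3S)-3-hydroxy-3-methyl-1-{(2R,3R)-4-methylidene-2-[(1Z)-2-methyl-4-(trimethylsilyl)but-1-en-3-yn-1-yl]-5-oxooxolan-3-yl}-4-oxobutyl (2E)-4-{[tert-butyl(dimethyl)silyl]oxy}-2-methylbut-2-enoate | C=C1C(=O)O[C@H](/C=C(/C)C#C[Si](C)(C)C)[C@H]1[C@H](OC(=O)/C(C)=C/CO[Si](C)(C)C(C)(C)C)C[C@](C)(O)C=O
F2 | step 15 | (1R,3S)-3-hydroxy-1-{(2R,3R)-2-[(1Z)-4-iodo-2-methylbut-1-en-3-yn-1-yl]-4-methylidene-5-oxooxolan-3-yl}-3-methyl-4-oxobutyl (2E)-4-{[tert-butyl(dimethyl)silyl]oxy}-2-methylbut-2-enoate | C=C1C(=O)O[C@H](/C=C(/C)C#CI)[C@H]1[C@H](OC(=O)/C(C)=C/CO[Si](C)(C)C(C)(C)C)C[C@](C)(O)C=O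
F3 | step 15 | (3aR,4R,6S,10Z,11aR)-6,7-dihydroxy-6,10-dimethyl-3-methylidene-2-oxo-2,3,3a,4,5,6,7,11a-octahydro-8,9-didehydrocyclodeca[b]furan-4-yl (2E)-4-{[tert-butyl(dimethyl)silyl]oxy}-2-methylbut-2-enoate | C=C1C(=O)O[C@@H]2/C=C(/C)C#CC(O)[C@@](C)(O)C[C@@H](OC(=O)/C(C)=C/CO[Si](C)(C)C(C)(C)C)[C@@H]12
F4 | step 13 | (5R)-5-[(1Z)-2-methyl-4-(trimethylsilyl)but-1-en-3-yn-1-yl]-3-[(tributylstannyl)methyl]furan-2(5H)-one | O=C1O[C@H](/C=C(/C)C#C[Si](C)(C)C)C=C1C[Sn](CCCC)(CCCC)CCCC
F5 | step 13 | S-ethyl (2S,4R)-2,4-dihydroxy-2-methyl-4-{(2R,3R)-4-methylidene-2-[(1Z)-2-methyl-4-(trimethylsilyl)but-1-en-3-yn-1-yl]-5-oxooxolan-3-yl}butanethioate | C=C1C(=O)O[C@H](/C=C(/C)C#C[Si](C)(C)C)[C@H]1[C@H](O)C[C@](C)(O)C(=O)SCC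
F6 | step 5 | (3Z,5R)-8-{[tert-butyl(dimethyl)silyl]oxy}-3-methyl-1-(trimethylsilyl)oct-3-ene-1,6-diyn-5-ol | O[C@H](/C=C(/C)C#C[Si](C)(C)C)C#CCO[Si](C)(C)C(C)(C)C
F7 | step 5 | (2Z,4R,5Z)-1-{[tert-butyl(dimethyl)silyl]oxy}-2-iodo-6-methyl-8-(trimethylsilyl)octa-2,5-dien-7-yn-4-ol | O[C@H](/C=C(/C)C#C[Si](C)(C)C)/C=C(\I)CO[Si](C)(C)C(C)(C)C
F8 | step 5 | (5R)-3-({[tert-butyl(dimethyl)silyl]oxy}methyl)-5-[(1Z)-2-methyl-4-(trimethylsilyl)but-1-en-3-yn-1-yl]furan-2(5H)-one | O=C1O[C@H](/C=C(/C)C#C[Si](C)(C)C)C=C1CO[Si](C)(C)C(C)(C)C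
F9 | step 5 | (5R)-3-(hydroxymethyl)-5-[(1Z)-2-methyl-4-(trimethylsilyl)but-1-en-3-yn-1-yl]furan-2(5H)-one | O=C1O[C@H](/C=C(/C)C#C[Si](C)(C)C)C=C1CO
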